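The side chain (C1' benzylic to C17' methyl) has a saturated C1'–C14' tether between the resorcinol ring and the C15' carbinol, and this tether is read as a fully reduced polyyne. Its C7'–C8' bond is cut as the central single bond of a buta-1,3-diyne (C6'≡C7'–C8'≡C9'), so both carbons are acetylenic termini of like polarity, one made electrophilic as a 1-bromoalkyne. A Cadiot–Chodkiewicz coupling joins an aryl heptadiyne (ring plus C1'–C7') to a bromodiynol (C8'–C17', stereocentre from (S)-1,2-epoxybutane), giving a tetrayne with the complete skeleton. One hydrogenation then removes four alkynes and both benzyl ethers.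

Key step: step 4

Assumption: 1,3-bis(benzyloxy)-5-bromobenzene, hepta-1,6-diyne, hexa-1,5-diyne (sold as a solution in pentane) and (S)-1,2-epoxybutane are taken as catalogue compounds; the target is the (15'S) alcohol.

Step 1
Reactants: 1 1,3-bis(benzyloxy)-5-bromobenzene; 2 hepta-1,6-diyne (4 equiv)
Product: 3 1,3-bis(benzyloxy)-5-(hepta-1,6-diyn-1-yl)benzene
Conditions: Pd(PhCN)2Cl2 (3 mol%), P(t-Bu)3·HBF4 (6 mol%), CuI (2 mol%), i-Pr2NH, dioxane, rt, degassed
Reagents that add atoms: none
Why: Sonogashira coupling, in which the electron-rich Pd(0)/P(t-Bu)3 catalyst should insert into the aryl C–Br bond at room temperature and the copper acetylide of 2 transmetalates, while the fourfold excess of the symmetric diyne limits the reaction to one terminus (the volatile excess is distilled off).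

Step 2
Reactants: 4 hexa-1,5-diyne (4 equiv); 5 (S)-1,2-epoxybutane
Product: 7 (S)-deca-5,9-diyn-3-ol, via lithium hexa-1,5-diyn-1-ide 6 (not isolated)
Conditions: n-BuLi (2 equiv), THF, −78 °C; BF3·OEt2 (2 equiv); then 5 (1 equiv), −78 °C; aq NH4Cl
Reagents that add atoms: none
Why: BF3-promoted opening of a terminal epoxide by a lithium acetylide (Yamaguchi–Hirao alkynylation), in which SN2 attack at the unsubstituted CH2 of 5 leaves the C–O bond at the stereocentre unbroken, so the (S) configuration of 5 becomes (3S) in 7, and the twofold excess of diyne over n-BuLi keeps the lithiation single.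

Step 3
Reactants: 7 (S)-deca-5,9-diyn-3-ol
Product: 8 (S)-10-bromodeca-5,9-diyn-3-ol
Conditions: NBS (1.1 equiv), AgNO3 (10 mol%), acetone, rt, dark
Reagents that add atoms: N-bromosuccinimide, O=C1CCC(=O)N1Br
Why: Silver-catalysed electrophilic bromination of a terminal alkyne with NBS (via the silver acetylide) under neutral conditions, which should leave the secondary alcohol, the internal alkyne and the stereocentre untouched.

Step 4
Reactants: 3 1,3-bis(benzyloxy)-5-(hepta-1,6-diyn-1-yl)benzene (1.2 equiv); 8 (S)-10-bromodeca-5,9-diyn-3-ol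
Product: 9 (S)-17-[3,5-bis(benzyloxy)phenyl]heptadeca-5,9,11,16-tetrayn-3-ol
Conditions: CuCl (10 mol%), NH2OH·HCl (30 mol%), n-BuNH2, H2O/MeOH/THF, 0 °C to rt, argon, slow addition of 8; aq NH4Cl/EDTA work-up
Reagents that add atoms: none
Why: Cadiot–Chodkiewicz coupling, in which the amine and Cu(I) turn the terminal C–H of 3 into a copper(I) acetylide that adds oxidatively to the C(sp)–Br bond of 8 and reductively eliminates the C(sp)–C(sp) bond that becomes C7'–C8' of the target. Both carbons are acetylide-type donors, and their union is possible because one of them is polarity-reversed as a 1-bromoalkyne. No ring is closed and no stereocentre is formed; the C3 carbinol of 8 lies six bonds from the reacting terminus and is not touched. The step needs hetero- over homocoupling, which the substrates secure by bearing only one C–H terminus (3) and only one C–Br terminus (8), with hydroxylamine holding copper at +1 against Glaser dimerisation of 3 and slow addition of 8 against its reductive dimerisation. The internal alkynes, the free alcohol and the benzyl ethers should be inert to aqueous amine and Cu(I).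

Step 5
Reactants: 9 (S)-17-[3,5-bis(benzyloxy)phenyl]heptadeca-5,9,11,16-tetrayn-3-ol
Product: 10 Hansfordiol C [5-((15S)-15-hydroxyheptadecyl)benzene-1,3-diol]
Conditions: H2 (4 bar), 10% Pd/C, EtOAc/EtOH, rt
Reagents that add atoms: none
Why: Heterogeneous catalytic hydrogenation, in which Pd/C should saturate all four alkynes and hydrogenolyse both benzyl aryl ethers in the same operation, while the non-benzylic secondary carbinol C–O bond and its (S) configuration are not affected.

Compound list
1 | 1,3-bis(benzyloxy)-5-bromobenzene | Brc1cc(OCc2ccccc2)cc(OCc2ccccc2)c1 | starting material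
2 | hepta-1,6-diyne | C#CCCCC#C | starting material
3 | 1,3-bis(benzyloxy)-5-(hepta-1,6-diyn-1-yl)benzene | C#CCCCC#Cc1cc(OCc2ccccc2)cc(OCc2ccccc2)c1 | intermediate
4 | hexa-1,5-diyne | C#CCCC#C | starting material
5 | (S)-1,2-epoxybutane [(2S)-2-ethyloxirane] | CC[C@H]1CO1 | starting material
6 | lithium hexa-1,5-diyn-1-ide | [Li]C#CCCC#C | intermediate
7 | (S)-deca-5,9-diyn-3-ol | CC[C@H](O)CC#CCCC#C | intermediate
8 | (S)-10-bromodeca-5,9-diyn-3-ol | CC[C@H](O)CC#CCCC#CBr | intermediate
9 | (S)-17-[3,5-bis(benzyloxy)phenyl]heptadeca-5,9,11,16-tetrayn-3-ol | CC[C@H](O)CC#CCCC#CC#CCCCC#Cc1cc(OCc2ccccc2)cc(OCc2ccccc2)c1 | intermediate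
10 | Hansfordiol C, 5-[(15S)-15-hydroxyheptadecyl]benzene-1,3-diol | CC[C@H](O)CCCCCCCCCCCCCCc1cc(O)cc(O)c1 | target

Total step count: 5
Longest linear sequence: 4 steps (steps 2, 3, 4, 5)

Steps most likely to fail

1. Step 4 (key step). The bromoalkyne may be consumed by reductive homocoupling, or may decompose in the basic copper medium, faster than it cross-couples. The fallback makes the same C7'–C8' bond with normal polarity, by SN2 alkylation of an acetylide with an sp3 iodide. It sets out from 1 and 7. Sonogashira coupling of 1 with purchased hept-6-yn-1-ol (conditions of step 1) should give 7-[3,5-bis(benzyloxy)phenyl]hept-6-yn-1-ol F1. Treatment with I2, PPh3 and imidazole (CH2Cl2, 0 °C) should convert it into 1,3-bis(benzyloxy)-5-(7-iodohept-1-yn-1-yl)benzene F2. Double deprotonation of 7 (n-BuLi, 2 equiv, THF/DMPU, −78 °C) should give the dilithium salt of (S)-deca-5,9-diyn-3-ol F3, which should be alkylated at carbon by F2 to give (S)-17-[3,5-bis(benzyloxy)phenyl]heptadeca-5,9,16-triyn-3-ol F4. Hydrogenation as in step 5 comes back to the route at 10.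

2. Step 2. The symmetric diyne may be lithiated at both ends so that one diyne opens two epoxides, or BF3 may oligomerise the epoxide before the acetylide attacks. The fallback uses a C6 donor with only one reactive end and no Lewis acid. It sets out from 5. Purchased 6-chloro-1-(trimethylsilyl)hex-1-yne and Mg in THF should give [6-(trimethylsilyl)hex-5-yn-1-yl]magnesium chloride F5, which should open 5 at the CH2 under CuI catalysis (THF, −30 °C) to give (S)-10-(trimethylsilyl)dec-9-yn-3-ol F6. Desilylative bromination (NBS, catalytic AgNO3, acetone) should give (S)-10-bromodec-9-yn-3-ol F7. Cadiot–Chodkiewicz coupling with 3 as in step 4 should give (S)-17-[3,5-bis(benzyloxy)phenyl]heptadeca-9,11,16-triyn-3-ol F8, and hydrogenation as in step 5 comes back to the route at 10.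

3. Step 5. On palladium the partly reduced chain may undergo double-bond migration from C13' toward the C15' carbinol, which would end by way of an enol in the ethyl ketone. Traces of copper or bromide from step 4 may also poison the catalyst and stall the reduction. The fallback separates the two tasks and saturates the chain without a metal hydride. It sets out from 9. Diimide (TsNHNH2, NaOAc, DME/H2O, reflux, large excess added in portions) should reduce all four alkynes without migration and leave the benzyl ethers, giving (S)-17-[3,5-bis(benzyloxy)phenyl]heptadecan-3-ol F9. Hydrogenolysis of the two benzyl ethers on the now saturated chain (H2, Pd/C, EtOH) comes back to the route at 10.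

Further compounds
F1 | step 4 | 7-[3,5-bis(benzyloxy)phenyl]hept-6-yn-1-ol | OCCCCCC#Cc1cc(OCc2ccccc2)cc(OCc2ccccc2)c1
F2 | step 4 | 1,3-bis(benzyloxy)-5-(7-iodohept-1-yn-1-yl)benzene | ICCCCCC#Cc1cc(OCc2ccccc2)cc(OCc2ccccc2)c1
F3 | step 4 | dilithium salt of (S)-deca-5,9-diyn-3-ol | CC[C@H](O[Li])CC#CCCC#C[Li]
F4 | step 4 | (S)-17-[3,5-bis(benzyloxy)phenyl]heptadeca-5,9,16-triyn-3-ol | CC[C@H](O)CC#CCCC#CCCCCCC#Cc1cc(OCc2ccccc2)cc(OCc2ccccc2)c1
F5 | step 2 | [6-(trimethylsilyl)hex-5-yn-1-yl]magnesium chloride | C[Si](C)(C)C#CCCCC[Mg]Cl
F6 | step 2 | (S)-10-(trimethylsilyl)dec-9-yn-3-ol | CC[C@H](O)CCCCCC#C[Si](C)(C)C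
F7 | step 2 | (S)-10-bromodec-9-yn-3-ol | CC[C@H](O)CCCCCC#CBr
F8 | step 2 | (S)-17-[3,5-bis(benzyloxy)phenyl]heptadeca-9,11,16-triyn-3-ol | CC[C@H](O)CCCCCC#CC#CCCCC#Cc1cc(OCc2ccccc2)cc(OCc2ccccc2)c1
F9 | step 5 | (S)-17-[3,5-bis(benzyloxy)phenyl]heptadecan-3-ol | CC[C@H](O)CCCCCCCCCCCCCCc1cc(OCc2ccccc2)cc(OCc2ccccc2)c1
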